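**Plan**
- Retrosynthesis: the second C6 methyl is removed first (ketal methylation), then the O1–C6 bond is cut. The ring segment O1–C2(quaternary)–C3(oxygenated)–C4=C5–C6(oxygenated) is the oxidation pattern of a 2,5-disubstituted furan, so the pyran goes back to a tertiary 5-methylfuran-2-yl carbinol: C2 is the carbinol carbon and the furan 5-methyl is one C6 methyl.
- The cyclohexane is cut at C5′–C6′ (ring-closing metathesis, then saturation), the C2–C1′ bond by allylboration of 2-acetyl-5-methylfuran, and C3′–Br/C4′–Cl by bromochlorination of a Z-allylic alcohol.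
- Forward: acyclic bromochloride → E-allylboronic acid → union with the furyl ketone → carbocycle, closed and saturated while the furan is still aromatic → furan-to-pyranone ring expansion → C3 reduction → C6 methylation.
- Stereochemistry: C3′/C4′ from catalyst-controlled anti addition to the Z-alkene; C2 and C1′ together from the chair-like BINOL-catalysed addition of the E-allylboronic acid; C3 from oxazaborolidine-controlled reduction; C6 ends non-stereogenic.

Key step: step 10

Remark on numbering: locants follow the target (pyran O1, C2 quaternary, C3 carbinol, C4=C5, C6; cyclohexane C1′ on C2, C3′ with Br, C4′ with Cl and CH3); pyran intermediates keep these locants.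
Assumption: the sense of induction of each chiral catalyst is taken from its usual model ((R)-BINOL derivative for Re-face allylation of the aryl methyl ketone, the Schiff-base ligand enantiomer that brominates the C3 Si face of 4, (S)-CBS for Si-face hydride delivery at C3); should a sense prove opposite, the mirror-image catalyst is used.

**Step 1**
Reactants: 1 prop-2-yn-1-ol; 2 3-bromoprop-1-ene (allyl bromide)
Product: 4 (2Z)-2-methylhexa-2,5-dien-1-ol, via vinylmagnesium alkoxide 3 (not isolated)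
Conditions: CH3MgBr (3 equiv), CuI (10 mol%), THF, −10 °C → rt; then 2, 0 °C → rt; aq. NH4Cl
Reagents that add atoms: methylmagnesium bromide, C[Mg]Br
Why: Copper-catalysed anti-carbomagnesiation of the propargylic alkoxide puts methyl on C2 and magnesium on C3 cis to the CH2O group (five-membered chelate), so copper-assisted allylation of that vinylmagnesium should give the Z-trisubstituted allylic alcohol as one geometric isomer.

**Step 2**
Reactants: 4 (2Z)-2-methylhexa-2,5-dien-1-ol
Product: 5 (2S,3S)-3-bromo-2-chloro-2-methylhex-5-en-1-ol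
Conditions: NBS, ClTi(OiPr)3, chiral tridentate Schiff-base ligand (salicylaldimine of a β-amino alcohol, 20 mol%), hexanes, −20 °C
Reagents that add atoms: N-bromosuccinimide, O=C1CCC(=O)N1Br; chlorotitanium triisopropoxide, CC(C)O[Ti](Cl)(OC(C)C)OC(C)C
Why: Titanium-alkoxide-directed catalytic enantioselective bromochlorination of an allylic alcohol: bromine is delivered to the C3 Si face chosen by the chiral titanium complex and chloride opens the bromonium ion anti at the tertiary C2 (Markovnikov), so Z geometry plus anti addition fix the (2S,3S) pair (C4′ and C3′ of the target) while the undirected terminal alkene is left alone.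

**Step 3**
Reactants: 5 (2S,3S)-3-bromo-2-chloro-2-methylhex-5-en-1-ol; 6 (2Z)-but-2-ene-1,4-diol
Product: 7 (2E,5S,6S)-5-bromo-6-chloro-6-methylhept-2-ene-1,7-diol
Conditions: second-generation Hoveyda–Grubbs catalyst RuCl2(H2IMes)(=CH–C6H4–2-OiPr) (5 mol%; H2IMes = 1,3-dimesitylimidazolidin-2-ylidene), 6 (4 equiv), CH2Cl2, 40 °C
Reagents that add atoms: none
Why: Olefin cross-metathesis of the unhindered terminal alkene with an excess of the symmetrical allylic diol should give mainly the thermodynamically favoured E-allylic alcohol, with no stereocentre formed and the halogenated carbons untouched.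

**Step 4**
Reactants: 7 (2E,5S,6S)-5-bromo-6-chloro-6-methylhept-2-ene-1,7-diol
Product: 8 [(2E,5S,6S)-5-bromo-6-chloro-7-hydroxy-6-methylhept-2-en-1-yl]boronic acid
Conditions: B2(OH)4, H2PdCl4 (5 mol%), DMSO/MeOH, rt, argon; extracted under argon and used at once
Reagents that add atoms: tetrahydroxydiboron, OB(O)B(O)O
Why: Palladium-catalysed borylation of an allylic alcohol with tetrahydroxydiboron passes through an η3-allyl intermediate that is borylated at its unsubstituted terminus, so the linear E-allylboronic acid is expected (any Z-isomer from step 3 should converge) and the hindered primary alcohol and both C–halogen bonds remain spectators.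

**Step 5**
Reactants: 8 [(2E,5S,6S)-5-bromo-6-chloro-7-hydroxy-6-methylhept-2-en-1-yl]boronic acid; 9 1-(5-methylfuran-2-yl)ethan-1-one (2-acetyl-5-methylfuran)
Product: 10 (2S,3S,5R,6R)-3-bromo-2-chloro-5-ethenyl-2-methyl-6-(5-methylfuran-2-yl)heptane-1,6-diol
Conditions: (R)-3,3′-dibromo-BINOL (20 mol%), t-BuOH, 3 Å molecular sieves, toluene, 0 °C → rt; aq. NaHCO3
Reagents that add atoms: none
Why: Chiral-diol-catalysed asymmetric allylboration of a ketone: the BINOL-bound boronate adds through a chair-like Zimmerman–Traxler transition state with the furyl group and the E-γ-substituent equatorial, which sets the anti relation of the C2 hydroxyl and the C2′ arm (hence C1′), while the catalyst selects the Re face of the ketone (C2 = R); because 8 is already one enantiomer, any minor isomers are diastereomers and separable.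

**Step 6**
Reactants: 10 (2S,3S,5R,6R)-3-bromo-2-chloro-5-ethenyl-2-methyl-6-(5-methylfuran-2-yl)heptane-1,6-diol
Product: 11 (2S,3S,5R,6R)-3-bromo-2-chloro-5-ethenyl-6-hydroxy-2-methyl-6-(5-methylfuran-2-yl)heptanal
Conditions: Dess–Martin periodinane, NaHCO3, CH2Cl2, 0 °C
Reagents that add atoms: none
Why: Dess–Martin oxidation takes the primary alcohol to the aldehyde under buffered conditions; the tertiary furyl carbinol cannot be oxidised and the α-carbon is quaternary, so neither epimerisation nor β-elimination is possible.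

**Step 7**
Reactants: 11 (2S,3S,5R,6R)-3-bromo-2-chloro-5-ethenyl-6-hydroxy-2-methyl-6-(5-methylfuran-2-yl)heptanal
Product: 12 (2R,3R,5S,6S)-5-bromo-6-chloro-3-ethenyl-6-methyl-2-(5-methylfuran-2-yl)oct-7-en-2-ol
Conditions: Ph3PCH3Br, KN(SiMe3)2 (2.5 equiv each), THF, −78 → 0 °C
Reagents that add atoms: methyltriphenylphosphonium bromide, C[P+](c1ccccc1)(c1ccccc1)c1ccccc1.[Br-]
Why: Wittig methylenation of the non-enolisable α-chloro aldehyde should install the second terminal alkene at low temperature, with excess ylide covering the free tertiary hydroxyl.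

**Step 8**
Reactants: 12 (2R,3R,5S,6S)-5-bromo-6-chloro-3-ethenyl-6-methyl-2-(5-methylfuran-2-yl)oct-7-en-2-ol
Product: 13 (1R)-1-[(1R,4S,5S)-5-bromo-4-chloro-4-methylcyclohex-2-en-1-yl]-1-(5-methylfuran-2-yl)ethan-1-ol
Conditions: second-generation Grubbs catalyst RuCl2(=CHPh)(PCy3)(H2IMes) (5 mol%), CH2Cl2, 40 °C; filtration through Et3N-deactivated silica
Reagents that add atoms: none
Why: Ring-closing metathesis of the 1,7-diene should close the six-membered carbocycle (C5′=C6′) with loss of ethene; the β-bromine retards ionisation of the allylic tertiary chloride and no stereocentre is touched.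

**Step 9**
Reactants: 13 (1R)-1-[(1R,4S,5S)-5-bromo-4-chloro-4-methylcyclohex-2-en-1-yl]-1-(5-methylfuran-2-yl)ethan-1-ol
Product: 14 (1R)-1-[(1S,3S,4S)-3-bromo-4-chloro-4-methylcyclohexyl]-1-(5-methylfuran-2-yl)ethan-1-ol
Conditions: 2-nitrobenzenesulfonylhydrazide (excess), Et3N, CH2Cl2, rt
Reagents that add atoms: none
Why: Diimide reduction: diazene generated in situ transfers H2 in a concerted syn manner to the cis-disubstituted ring alkene only, the aromatic furan and the C–Br and C–Cl bonds being inert to it, and no stereocentre is created.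

**Step 10**
Reactants: 14 (1R)-1-[(1S,3S,4S)-3-bromo-4-chloro-4-methylcyclohexyl]-1-(5-methylfuran-2-yl)ethan-1-ol
Product: 16 (2R)-2-[(1S,3S,4S)-3-bromo-4-chloro-4-methylcyclohexyl]-6-hydroxy-2,6-dimethyl-2H-pyran-3(6H)-one, via Z-enedione 15 (not isolated)
Conditions: NBS (1.05 equiv), NaHCO3, THF/H2O (4:1), 0 °C
Reagents that add atoms: water, O
Why: Electrophilic bromine from NBS attacks the electron-rich furan at an α-carbon and water adds at the other α-position; loss of HBr from the 2,5-dioxygenated dihydrofuran unmasks the Z-enedione 15, whose tertiary C2 hydroxyl adds to the distal methyl ketone. This is the Achmatowicz rearrangement, established for secondary and tertiary 2-furyl carbinols. The pyranone ring closes by 6-exo-trig hemiketalisation (O1–C6), the Z geometry needed for closure being inherited from the furan ring. The only new stereocentre, the hemiketal carbon C6, is uncontrolled and does not matter because it becomes the gem-dimethyl carbon, while C2 is quaternary and cannot epimerise. The step needs chemoselective oxidation of the furan: this is secured by having saturated the ring alkene beforehand, so the furan is the only π-nucleophile left, and by the NaHCO3 buffer, which keeps HBr from ionising the tertiary furfuryl alcohol.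

**Step 11**
Reactants: 16 (2R)-2-[(1S,3S,4S)-3-bromo-4-chloro-4-methylcyclohexyl]-6-hydroxy-2,6-dimethyl-2H-pyran-3(6H)-one
Product: 17 (2R)-2-[(1S,3S,4S)-3-bromo-4-chloro-4-methylcyclohexyl]-6-methoxy-2,6-dimethyl-2H-pyran-3(6H)-one
Conditions: HC(OMe)3, MeOH, pyridinium p-toluenesulfonate (cat.), rt
Reagents that add atoms: trimethyl orthoformate, COC(OC)OC; methanol, CO
Why: Acid-catalysed ketalisation through the ring oxocarbenium ion, driven by the orthoformate, exchanges the tertiary hemiketal hydroxyl for methoxy, which blocks ring opening and provides the leaving group for step 13; the C6 epimer mixture is inconsequential.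

**Step 12**
Reactants: 17 (2R)-2-[(1S,3S,4S)-3-bromo-4-chloro-4-methylcyclohexyl]-6-methoxy-2,6-dimethyl-2H-pyran-3(6H)-one
Product: 18 (2R,3R)-2-[(1S,3S,4S)-3-bromo-4-chloro-4-methylcyclohexyl]-6-methoxy-2,6-dimethyl-3,6-dihydro-2H-pyran-3-ol
Conditions: (S)-2-methyl-CBS-oxazaborolidine (20 mol%), BH3·SMe2, THF, −30 °C; MeOH quench
Reagents that add atoms: none
Why: Corey–Bakshi–Shibata reduction should give 1,2-reduction of the enone with hydride delivered to the Si face of C3 (quaternary C2 as the large flank), placing the hydroxyl cis to the cyclohexyl group and setting C3 as R under reagent control.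

**Step 13**
Reactants: 18 (2R,3R)-2-[(1S,3S,4S)-3-bromo-4-chloro-4-methylcyclohexyl]-6-methoxy-2,6-dimethyl-3,6-dihydro-2H-pyran-3-ol
Product: 19 (2R,3R)-2-[(1S,3S,4S)-3-bromo-4-chloro-4-methylcyclohexyl]-2,6,6-trimethyl-3,6-dihydro-2H-pyran-3-ol
Conditions: AlMe3 (3 equiv), toluene, −78 → −20 °C; aq. potassium sodium tartrate
Reagents that add atoms: trimethylaluminium, C[Al](C)C
Why: Lewis-acid-mediated ketal substitution: AlMe3 ionises the C6 methoxy group to the ring oxocarbenium ion and transfers methyl to C6 within the ion pair, making C6 a non-stereogenic gem-dimethyl carbon; one equivalent is consumed by the C3 hydroxyl, and low temperature in a non-polar solvent is chosen to spare the tertiary chloride.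

**Compound list**
1 | prop-2-yn-1-ol (propargyl alcohol) | C#CCO | starting material
2 | 3-bromoprop-1-ene (allyl bromide) | C=CCBr | starting material
3 | bromomagnesium (2Z)-3-(bromomagnesio)-2-methylprop-2-en-1-olate | Br[Mg]/C=C(/C)CO[Mg]Br | intermediate
4 | (2Z)-2-methylhexa-2,5-dien-1-ol | C=CC/C=C(/C)CO | intermediate
5 | (2S,3S)-3-bromo-2-chloro-2-methylhex-5-en-1-ol | C=CC[C@H](Br)[C@@](C)(Cl)CO | intermediate
6 | (2Z)-but-2-ene-1,4-diol | OC/C=C\CO | starting material
7 | (2E,5S,6S)-5-bromo-6-chloro-6-methylhept-2-ene-1,7-diol | OC/C=C/C[C@H](Br)[C@@](C)(Cl)CO | intermediate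
8 | [(2E,5S,6S)-5-bromo-6-chloro-7-hydroxy-6-methylhept-2-en-1-yl]boronic acid | OB(O)C/C=C/C[C@H](Br)[C@@](C)(Cl)CO | intermediate
9 | 1-(5-methylfuran-2-yl)ethan-1-one (2-acetyl-5-methylfuran) | CC(=O)c1ccc(C)o1 | starting material
10 | (2S,3S,5R,6R)-3-bromo-2-chloro-5-ethenyl-2-methyl-6-(5-methylfuran-2-yl)heptane-1,6-diol | Cc1ccc(o1)[C@@](C)([C@H](C[C@H](Br)[C@@](C)(Cl)CO)C=C)O | intermediate
11 | (2S,3S,5R,6R)-3-bromo-2-chloro-5-ethenyl-6-hydroxy-2-methyl-6-(5-methylfuran-2-yl)heptanal | Cc1ccc(o1)[C@@](C)([C@H](C[C@H](Br)[C@@](C)(Cl)C=O)C=C)O | intermediate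
12 | (2R,3R,5S,6S)-5-bromo-6-chloro-3-ethenyl-6-methyl-2-(5-methylfuran-2-yl)oct-7-en-2-ol | Cc1ccc(o1)[C@@](C)([C@H](C[C@H](Br)[C@@](C)(Cl)C=C)C=C)O | intermediate
13 | (1R)-1-[(1R,4S,5S)-5-bromo-4-chloro-4-methylcyclohex-2-en-1-yl]-1-(5-methylfuran-2-yl)ethan-1-ol | Cc1ccc(o1)[C@@](C)([C@H]2C=C[C@](C)(Cl)[C@@H](Br)C2)O | intermediate
14 | (1R)-1-[(1S,3S,4S)-3-bromo-4-chloro-4-methylcyclohexyl]-1-(5-methylfuran-2-yl)ethan-1-ol | Cc1ccc(o1)[C@@](C)([C@H]2CC[C@](C)(Cl)[C@@H](Br)C2)O | intermediate
15 | (3Z,6R)-6-[(1S,3S,4S)-3-bromo-4-chloro-4-methylcyclohexyl]-6-hydroxyhept-3-ene-2,5-dione | CC(=O)/C=C\C(=O)[C@](C)(O)[C@H]1CC[C@](C)(Cl)[C@@H](Br)C1 | intermediate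
16 | (2R)-2-[(1S,3S,4S)-3-bromo-4-chloro-4-methylcyclohexyl]-6-hydroxy-2,6-dimethyl-2H-pyran-3(6H)-one (both C6 epimers) | CC1(O)C=CC(=O)[C@@](C)([C@H]2CC[C@](C)(Cl)[C@@H](Br)C2)O1 | intermediate
17 | (2R)-2-[(1S,3S,4S)-3-bromo-4-chloro-4-methylcyclohexyl]-6-methoxy-2,6-dimethyl-2H-pyran-3(6H)-one (both C6 epimers) | COC1(C)C=CC(=O)[C@@](C)([C@H]2CC[C@](C)(Cl)[C@@H](Br)C2)O1 | intermediate
18 | (2R,3R)-2-[(1S,3S,4S)-3-bromo-4-chloro-4-methylcyclohexyl]-6-methoxy-2,6-dimethyl-3,6-dihydro-2H-pyran-3-ol (both C6 epimers) | COC1(C)C=C[C@@H](O)[C@@](C)([C@H]2CC[C@](C)(Cl)[C@@H](Br)C2)O1 | intermediate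
19 | (2R,3R)-2-[(1S,3S,4S)-3-bromo-4-chloro-4-methylcyclohexyl]-2,6,6-trimethyl-3,6-dihydro-2H-pyran-3-ol | CC1(C)C=C[C@@H](O)[C@@](C)([C@H]2CC[C@](C)(Cl)[C@@H](Br)C2)O1 | target

Total step count: 13. Longest linear sequence: 13 steps (from 1 to 19; 2, 6 and 9 enter as purchased materials).

**Steps most likely to fail**

Step 2. Chloride may be delivered to C3 instead of the tertiary C2, or the titanium complex may discriminate the alkene faces poorly for this 2,3-disubstituted pattern. The fallback sets out from 4 and returns at 5. Sharpless asymmetric epoxidation (Ti(OiPr)4, L-(+)-diethyl tartrate, t-BuOOH, 4 Å sieves, CH2Cl2, −20 °C) should give [(2S,3R)-2-methyl-3-(prop-2-en-1-yl)oxiran-2-yl]methanol F1. Titanium-assisted opening at C3 with bromide (Ti(OiPr)4, Et2NH·HBr), with inversion, gives (2S,3S)-3-bromo-2-methylhex-5-ene-1,2-diol F2. Selective acylation of the primary hydroxyl (pivaloyl chloride, pyridine) gives (2S,3S)-3-bromo-2-hydroxy-2-methylhex-5-en-1-yl 2,2-dimethylpropanoate F3. SOCl2 with 2,6-lutidine then replaces the tertiary hydroxyl by chloride with net retention through the bromonium ion (double inversion), giving (2S,3S)-3-bromo-2-chloro-2-methylhex-5-en-1-yl 2,2-dimethylpropanoate F4, and reduction with iBu2AlH returns 5.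

Step 12. Hydride delivery may follow the ring's own bias (attack anti to a pseudo-axial C2 methyl) and override the catalyst, giving mainly the C3 epimer. The fallback sets out from 17 and returns at 18. Luche reduction (NaBH4, CeCl3·7H2O, MeOH, −78 °C) is used to make that epimer on purpose, (2R,3S)-2-[(1S,3S,4S)-3-bromo-4-chloro-4-methylcyclohexyl]-6-methoxy-2,6-dimethyl-3,6-dihydro-2H-pyran-3-ol F5. Mitsunobu inversion (PPh3, diisopropyl azodicarboxylate, 4-nitrobenzoic acid, THF) gives (2R,3R)-2-[(1S,3S,4S)-3-bromo-4-chloro-4-methylcyclohexyl]-6-methoxy-2,6-dimethyl-3,6-dihydro-2H-pyran-3-yl 4-nitrobenzoate F6, and methanolysis (K2CO3, MeOH) returns 18.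

Step 13. The Lewis acid may also ionise the tertiary C4′–Cl bond, or methyl may be transferred to C4 of the allylic oxocarbenium ion instead of C6. The fallback sets out from 18 and returns at 19 without a strong Lewis acid.
- Silylation (tert-butyldimethylsilyl triflate, 2,6-lutidine) gives tert-butyl{[(2R,3R)-2-[(1S,3S,4S)-3-bromo-4-chloro-4-methylcyclohexyl]-6-methoxy-2,6-dimethyl-3,6-dihydro-2H-pyran-3-yl]oxy}dimethylsilane F7.
- Mild hydrolysis (pyridinium p-toluenesulfonate, acetone/H2O) gives the hemiketal (2R,3R)-2-[(1S,3S,4S)-3-bromo-4-chloro-4-methylcyclohexyl]-3-{[tert-butyl(dimethyl)silyl]oxy}-2,6-dimethyl-3,6-dihydro-2H-pyran-6-ol F8.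
- CH3MgBr with CeCl3 adds to the ring-opened methyl ketone to give (3Z,5R,6R)-6-[(1S,3S,4S)-3-bromo-4-chloro-4-methylcyclohexyl]-5-{[tert-butyl(dimethyl)silyl]oxy}-2-methylhept-3-ene-2,6-diol F9.
- Catalytic camphorsulfonic acid ionises the tertiary allylic alcohol, and capture by the C2 hydroxyl closes the six-membered ring to tert-butyl{[(2R,3R)-2-[(1S,3S,4S)-3-bromo-4-chloro-4-methylcyclohexyl]-2,6,6-trimethyl-3,6-dihydro-2H-pyran-3-yl]oxy}dimethylsilane F10.
- Bu4NF removes the silyl group to give 19.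

Further compounds
F1 | step 2 | [(2S,3R)-2-methyl-3-(prop-2-en-1-yl)oxiran-2-yl]methanol | C=CC[C@H]1O[C@@]1(C)CO
F2 | step 2 | (2S,3S)-3-bromo-2-methylhex-5-ene-1,2-diol | C=CC[C@H](Br)[C@@](C)(O)CO
F3 | step 2 | (2S,3S)-3-bromo-2-hydroxy-2-methylhex-5-en-1-yl 2,2-dimethylpropanoate | C=CC[C@H](Br)[C@@](C)(O)COC(=O)C(C)(C)C
F4 | step 2 | (2S,3S)-3-bromo-2-chloro-2-methylhex-5-en-1-yl 2,2-dimethylpropanoate | C=CC[C@H](Br)[C@@](C)(Cl)COC(=O)C(C)(C)C
F5 | step 12 | (2R,3S)-2-[(1S,3S,4S)-3-bromo-4-chloro-4-methylcyclohexyl]-6-methoxy-2,6-dimethyl-3,6-dihydro-2H-pyran-3-ol | COC1(C)C=C[C@H](O)[C@@](C)([C@H]2CC[C@](C)(Cl)[C@@H](Br)C2)O1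
F6 | step 12 | (2R,3R)-2-[(1S,3S,4S)-3-bromo-4-chloro-4-methylcyclohexyl]-6-methoxy-2,6-dimethyl-3,6-dihydro-2H-pyran-3-yl 4-nitrobenzoate | COC1(C)C=C[C@@H](OC(=O)c3ccc(cc3)[N+](=O)[O-])[C@@](C)([C@H]2CC[C@](C)(Cl)[C@@H](Br)C2)O1
F7 | step 13 | tert-butyl{[(2R,3R)-2-[(1S,3S,4S)-3-bromo-4-chloro-4-methylcyclohexyl]-6-methoxy-2,6-dimethyl-3,6-dihydro-2H-pyran-3-yl]oxy}dimethylsilane | COC1(C)C=C[C@@H](O[Si](C)(C)C(C)(C)C)[C@@](C)([C@H]2CC[C@](C)(Cl)[C@@H](Br)C2)O1
F8 | step 13 | (2R,3R)-2-[(1S,3S,4S)-3-bromo-4-chloro-4-methylcyclohexyl]-3-{[tert-butyl(dimethyl)silyl]oxy}-2,6-dimethyl-3,6-dihydro-2H-pyran-6-ol | CC1(O)C=C[C@@H](O[Si](C)(C)C(C)(C)C)[C@@](C)([C@H]2CC[C@](C)(Cl)[C@@H](Br)C2)O1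
F9 | step 13 | (3Z,5R,6R)-6-[(1S,3S,4S)-3-bromo-4-chloro-4-methylcyclohexyl]-5-{[tert-butyl(dimethyl)silyl]oxy}-2-methylhept-3-ene-2,6-diol | CC(C)(O)/C=C\[C@@H](O[Si](C)(C)C(C)(C)C)[C@](C)(O)[C@H]1CC[C@](C)(Cl)[C@@H](Br)C1
F10 | step 13 | tert-butyl{[(2R,3R)-2-[(1S,3S,4S)-3-bromo-4-chloro-4-methylcyclohexyl]-2,6,6-trimethyl-3,6-dihydro-2H-pyran-3-yl]oxy}dimethylsilane | CC1(C)C=C[C@@H](O[Si](C)(C)C(C)(C)C)[C@@](C)([C@H]2CC[C@](C)(Cl)[C@@H](Br)C2)O1
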